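**Retrosynthetic overview**
1. The p-coumarate is attached last by an invertive (Mitsunobu) esterification of the C4-epimeric hydroazulene-3,4-diol; this sets C4.
2. The diol comes from one cationic cascade: a farnesyl-type tertiary allyl cation closes the C8–C8a bond onto a tetrasubstituted cyclopentene (seven-membered ring), then a 1,2-hydride shift C3→C3a occurs and the neighbouring acetate carries oxygen to the C3 cation.
3. The cascade substrate is made from a cyclopentene carbaldehyde and isoprene by asymmetric isoprenylboration, then acetylation.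
4. The cyclopentene carbaldehyde comes from (S)-limonene by selective hydrogenation, ozonolysis and aldol ring contraction.
5. Ring order: five-membered ring first (step 2), seven-membered ring second (step 5).

Assumption: the presumed biosynthesis is taken as farnesyl cation → C1–C7/C6–C10 bicyclisation → 1,2-hydride shift → oxygen capture at the tertiary ring cation, then oxygenation and acylation of the neighbouring ring carbon; positions below use the azulene numbering of the target (C3 carbinol, C3a ring-fusion CH, C4 ester carbon, C8a quaternary carbon).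

**Step 1**
Reactants: 1 (S)-(−)-limonene
Product: 2 (4S)-1-methyl-4-(propan-2-yl)cyclohex-1-ene
Conditions: H2 (1 atm), RhCl(PPh3)3 (1 mol%), toluene, 23 °C
Reagents that add atoms: none
Why: Chemoselective homogeneous hydrogenation reduces the 1,1-disubstituted isopropenyl alkene much faster than the trisubstituted ring alkene and leaves the stereocentre untouched.

**Step 2**
Reactants: 2 (4S)-1-methyl-4-(propan-2-yl)cyclohex-1-ene
Product: 4 (5R)-2-methyl-5-(propan-2-yl)cyclopent-1-ene-1-carbaldehyde, via keto aldehyde 3 (not isolated)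
Conditions: O3, CH2Cl2/MeOH, −78 °C; Me2S, −78 to 23 °C; then piperidine (0.2 equiv), AcOH (0.2 equiv), toluene, 80 °C
Reagents that add atoms: ozone, [O-][O+]=O
Why: Ozonolysis opens the ring alkene to the 1,6-keto aldehyde, whose piperidine enamine adds to the ketone and dehydrates (intramolecular aldol condensation) to the conjugated cyclopentene carbaldehyde; the isopropyl-bearing stereocentre is never alpha to a carbonyl and is carried through (the descriptor changes from S to R only through CIP priorities).

**Step 3**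
Reactants: 4 (5R)-2-methyl-5-(propan-2-yl)cyclopent-1-ene-1-carbaldehyde; 5 isoprene
Product: 7 (1R)-3-methylidene-1-[(5R)-2-methyl-5-(propan-2-yl)cyclopent-1-en-1-yl]pent-4-en-1-ol, via borinate ester 6 (not isolated)
Conditions: 5, potassium 2,2,6,6-tetramethylpiperidide, THF, −78 °C; (+)-Ipc2BOMe (from (−)-α-pinene); BF3·OEt2; then 4, −78 °C; NaOH, H2O2, 0 to 23 °C
Reagents that add atoms: none
Why: Brown-type asymmetric allylboration (isoprenylboration) through a closed chair transition state: the (−)-α-pinene-derived 2-methylidenebut-3-enylborane adds to the Re face of the aldehyde and sets the (1R)-carbinol under reagent control, the ring stereocentre being too remote to interfere.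

**Step 4**
Reactants: 7 (1R)-3-methylidene-1-[(5R)-2-methyl-5-(propan-2-yl)cyclopent-1-en-1-yl]pent-4-en-1-ol
Product: 8 (1R)-3-methylidene-1-[(5R)-2-methyl-5-(propan-2-yl)cyclopent-1-en-1-yl]pent-4-en-1-yl acetate
Conditions: Ac2O, pyridine, DMAP (5 mol%), CH2Cl2, 0 to 23 °C
Reagents that add atoms: acetic anhydride, CC(=O)OC(C)=O
Why: DMAP-catalysed acylation of the secondary alcohol touches no stereocentre and installs the neighbouring group used in step 5.

**Step 5**
Reactants: 8 (1R)-3-methylidene-1-[(5R)-2-methyl-5-(propan-2-yl)cyclopent-1-en-1-yl]pent-4-en-1-yl acetate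
Product: 13 (3R,3aS,4R,8aR)-6,8a-dimethyl-3-(propan-2-yl)-1,2,3,3a,4,5,8,8a-octahydroazulene-3,4-diol, via allyl cation 9 (not isolated), via ring-fusion acetoxonium ion 10 (not isolated), via six-membered acetoxonium ion 11 (not isolated), via hydroxy acetate 12 (not isolated)
Conditions: TfOH (1.05 equiv), CH2Cl2, 0.01 M, −78 to −30 °C; then 2 M NaOH, MeOH, 23 °C
Reagents that add atoms: none
Why: Proposed new method: protonation of the 2-substituted diene at its methylidene carbon gives tertiary allyl cation 9 (the allyl cation of farnesyl ionisation), whose primary terminus attacks the tetrasubstituted ring alkene (no Markovnikov bias) at the methyl-bearing carbon from the face opposite the isopropyl group while the acetate carbonyl closes anti on the other alkene carbon (five-membered 1,2-acyloxy participation, expected to beat the six-membered participation that spiro closure would need), forming the C8–C8a bond and setting C8a; the C3–H, anti-periplanar to the C3a–O bond of 10, then shifts to C3a with inversion (trans ring fusion) as the acetoxonium oxygen moves to C3 on the face of C4 (setting C3) to give ion 11, which stores the acid equivalent until hydroxide opens and saponifies it; the closest known reactions are acid-induced cation–olefin cyclisations of terpene dienes and acetates, acetoxonium neighbouring-group rearrangements of the Woodward–Prévost type, and the 1,2-hydride shift of the daucyl cation.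

**Step 6**
Reactants: 13 (3R,3aS,4R,8aR)-6,8a-dimethyl-3-(propan-2-yl)-1,2,3,3a,4,5,8,8a-octahydroazulene-3,4-diol; 14 (2E)-3-(4-hydroxyphenyl)prop-2-enoic acid
Product: 15 (3R,3aS,4S,8aR)-3-hydroxy-6,8a-dimethyl-3-(propan-2-yl)-1,2,3,3a,4,5,8,8a-octahydroazulen-4-yl (2E)-3-(4-hydroxyphenyl)prop-2-enoate
Conditions: PPh3, DIAD, THF, 0 to 23 °C
Reagents that add atoms: none
Why: Mitsunobu esterification: the alkoxyphosphonium of the secondary C4 hydroxyl is displaced by the carboxylate with inversion (4R to 4S); the carboxylic acid (pKa about 4.6) reacts in preference to the phenol (pKa about 9.5) and the tertiary C3 hydroxyl is not activated.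

**Compound list**
1 | (4S)-1-methyl-4-(prop-1-en-2-yl)cyclohex-1-ene, (S)-(−)-limonene | CC1=CC[C@H](CC1)C(C)=C | starting material
2 | (4S)-1-methyl-4-(propan-2-yl)cyclohex-1-ene | CC1=CC[C@H](CC1)C(C)C | intermediate
3 | (3S)-6-oxo-3-(propan-2-yl)heptanal | CC(=O)CC[C@@H](CC=O)C(C)C | intermediate
4 | (5R)-2-methyl-5-(propan-2-yl)cyclopent-1-ene-1-carbaldehyde | CC1=C(C=O)[C@H](CC1)C(C)C | intermediate
5 | isoprene | C=CC(C)=C | starting material
6 | diisopinocampheylborinate ester of 7 | C=CC(=C)C[C@@H](OB([C@H]2C[C@H]3C[C@H](C3(C)C)[C@@H]2C)[C@H]2C[C@H]3C[C@H](C3(C)C)[C@@H]2C)C1=C(C)CC[C@@H]1C(C)C | intermediate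
7 | (1R)-3-methylidene-1-[(5R)-2-methyl-5-(propan-2-yl)cyclopent-1-en-1-yl]pent-4-en-1-ol | C=CC(=C)C[C@@H](O)C1=C(C)CC[C@@H]1C(C)C | intermediate
8 | (1R)-3-methylidene-1-[(5R)-2-methyl-5-(propan-2-yl)cyclopent-1-en-1-yl]pent-4-en-1-yl acetate | C=CC(=C)C[C@@H](OC(C)=O)C1=C(C)CC[C@@H]1C(C)C | intermediate
9 | tertiary allyl cation from protonation of the diene of 8 (triflate salt, cation shown) | C=C[C+](C)C[C@@H](OC(C)=O)C1=C(C)CC[C@@H]1C(C)C | intermediate
10 | ring-fusion acetoxonium ion: 2-methyl-1,3-dioxolan-2-ylium fused across C4 and C3a after C8–C8a closure (cation shown) | CC1=CC[C@@]2(C)CC[C@H](C(C)C)[C@]23[O+]=C(C)O[C@@H]3C1 | intermediate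
11 | six-membered acetoxonium ion: 2-methyl-1,3-dioxan-2-ylium spanning the C4 and C3 oxygens, H on C3a (cation shown) | CC1=CC[C@@]2(C)CC[C@@]3(C(C)C)[C@@H]2[C@@H](C1)OC(C)=[O+]3 | intermediate
12 | (3R,3aS,4R,8aR)-3-hydroxy-6,8a-dimethyl-3-(propan-2-yl)-1,2,3,3a,4,5,8,8a-octahydroazulen-4-yl acetate | CC1=CC[C@@]2(C)CC[C@@](O)(C(C)C)[C@@H]2[C@H](OC(C)=O)C1 | intermediate
13 | (3R,3aS,4R,8aR)-6,8a-dimethyl-3-(propan-2-yl)-1,2,3,3a,4,5,8,8a-octahydroazulene-3,4-diol | CC1=CC[C@@]2(C)CC[C@@](O)(C(C)C)[C@@H]2[C@H](O)C1 | intermediate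
14 | (2E)-3-(4-hydroxyphenyl)prop-2-enoic acid, p-coumaric acid | OC(=O)/C=C/c1ccc(O)cc1 | starting material
15 | (3R,3aS,4S,8aR)-3-hydroxy-6,8a-dimethyl-3-(propan-2-yl)-1,2,3,3a,4,5,8,8a-octahydroazulen-4-yl (2E)-3-(4-hydroxyphenyl)prop-2-enoate | CC1=CC[C@@]2(C)CC[C@@](O)(C(C)C)[C@@H]2[C@@H](OC(=O)/C=C/c2ccc(O)cc2)C1 | target

**Totals and risks**
Total step count: 6. Longest linear sequence: 6 steps (1 to 15).

The three steps most likely to fail are steps 5, 6 and 3.

Step 5 (cation cascade). The allyl cation may close on the acyl-bearing alkene carbon (spiro[4.5]decane, acorane-type products), the sequence may stop at ion 10, or elimination may win over the hydride shift.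

Step 6 (Mitsunobu inversion). The secondary alcohol is hindered and next to the ring fusion, so elimination, phenol alkylation or no reaction are possible. The fallback inverts C4 by oxidation and directed reduction and then acylates with retention; it sets out from 13 and comes back at 15. Dess–Martin periodinane gives the hydroxy ketone F1. Me4NBH(OAc)3 in MeCN/AcOH delivers hydride from the boron bound to the C3 hydroxyl and gives the anti-1,3-diol jaeschkeanadiol F2 with the natural (4S) configuration. EDC·HCl and DMAP with (E)-3-[4-(tert-butyldimethylsilyloxy)phenyl]prop-2-enoic acid give the silyl-protected target F3. Bu4NF buffered with AcOH gives 15.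

Step 3 (asymmetric isoprenylboration). The tetrasubstituted enal is hindered and reagent control may be incomplete. The fallback sets the carbinol by ketone reduction; it sets out from 4 and comes back at 7. Addition of (2-methylidenebut-3-en-1-yl)magnesium bromide (from the potassium reagent and MgBr2) gives 7 together with its (1S)-epimer F4. MnO2 oxidises the mixture to the dienyl ketone F5. (S)-2-Methyl-CBS-oxazaborolidine with BH3·SMe2 reduces F5 to 7.

Further compounds
F1 | step 6 | (3R,3aR,8aR)-3-hydroxy-6,8a-dimethyl-3-(propan-2-yl)-2,3,3a,5,8,8a-hexahydroazulen-4(1H)-one | CC1=CC[C@@]2(C)CC[C@@](O)(C(C)C)[C@@H]2C(=O)C1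
F2 | step 6 | (3R,3aS,4S,8aR)-6,8a-dimethyl-3-(propan-2-yl)-1,2,3,3a,4,5,8,8a-octahydroazulene-3,4-diol, jaeschkeanadiol | CC1=CC[C@@]2(C)CC[C@@](O)(C(C)C)[C@@H]2[C@@H](O)C1
F3 | step 6 | (3R,3aS,4S,8aR)-3-hydroxy-6,8a-dimethyl-3-(propan-2-yl)-1,2,3,3a,4,5,8,8a-octahydroazulen-4-yl (2E)-3-[4-(tert-butyldimethylsilyloxy)phenyl]prop-2-enoate | CC1=CC[C@@]2(C)CC[C@@](O)(C(C)C)[C@@H]2[C@@H](OC(=O)/C=C/c3ccc(O[Si](C)(C)C(C)(C)C)cc3)C1
F4 | step 3 | (1S)-3-methylidene-1-[(5R)-2-methyl-5-(propan-2-yl)cyclopent-1-en-1-yl]pent-4-en-1-ol | C=CC(=C)C[C@H](O)C1=C(C)CC[C@@H]1C(C)C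
F5 | step 3 | 3-methylidene-1-[(5R)-2-methyl-5-(propan-2-yl)cyclopent-1-en-1-yl]pent-4-en-1-one | C=CC(=C)CC(=O)C1=C(C)CC[C@@H]1C(C)C
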